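The runs were generated by integration for an exercise; noise was put on by code.

The amounts come first: eta holds 1.20 equivalents of partner per substrate, and each substrate can take up 2.

| setting | north | east | south | eta | beta |
|---|---|---|---|---|---|
| substrate | 0.30 M | 0.30 M | 0.30 M | 0.30 M | 0.30 M |
| partner | 0.29 M | 0.60 M | 1.1 M | 0.360 M | 0.900 M |
| remark | run made earlier | run made earlier | run made earlier |  |  |
| time |  |  |  | 40 h | 40 h |

- north (time / h: single product / %, double product / %): 5.00: 68.4, 13.4; 15.0: 69.7, 13.6; 25.0: 68.9, 14.9; 40.0: 69.1, 13.5
- east (time / h: single product / %, double product / %): 5.00: 14.8, 86.5; 15.0: 4.4, 95.7; 25.0: 4.1, 95.4; 40.0: 3.0, 99.8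
- south (time / h: single product / %, double product / %): 3.00: 0.3, 98.8; 8.00: 0, 98.2; 15.0: 1.7, 99.5; 40.0: 0, 101.6

(standard deviation of a reading: 1 percentage point)

- the numbers in the tables scatter by 1 percentage point (one standard deviation)

- which of these holds the largest part of the substrate at the end of eta (double product / substrate / single product)
- which of these holds the largest part of the substrate at the end of beta (double product / substrate / single product)
- amount of single product at the end of eta, in percent of the substrate charged

At 40.0 h north reads 69.1% single product and 13.5% double product, which leaves 17.4% substrate. From these I read Q = 20.3, the sharing ratio:

Q = [single product] × [single product] / ([substrate] × [double product])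

Chance sharing between like sites is the zero of this scale, at Q = 4. I build eta up one process at a time.

Main step, substrate + partner → single product: it takes 1 equivalent and eta has more, so I get 100 percent single product.

Second step, single product + partner → double product, at chance: single product falls to 48.0%.

Second step at north's Q, with [single product] + 2[double product] = 1.20 equivalents:

double product 27.5%, single product 64.9%, substrate 7.53%

The rest: north reads about the same single product at 5.00 h, 68.4%, as at 40.0 h, having taken up 0.961 of 0.967 equivalents, with partner as limiting reagent. So I add nothing for the hours. Beta, at 3.00 equivalents, lies above east's 2.00, and east reads 99.8% double product, so I expect double product there.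

The forecast, reading the flask as “two successive steps”, names single product for eta and double product for beta, with 67% single product in eta, above my 64.9%.

The flask gives 67.6% single product in eta, where single product holds most, and double product holds most in beta.

    substrate + partner → single product (k = 0.00590 M⁻¹ s⁻¹)
    partner + single product → double product (k = 0.00100 M⁻¹ s⁻¹)
    substrate → decomposition product (k = 8.80 × 10⁻⁷ s⁻¹)

Eta's end values give Q = 32.2. A neighbour of eta is charged with 0.75 M substrate and so holds 0.480 equivalents of partner, its other charges and the time as in eta. North's Q gives double product 1.80%, single product 44.4% and substrate 53.8%. That neighbour flask gives 43.0% single product and 2.49% double product, and substrate holds most at 48.0%, beside 6.49% decomposition product.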